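The α‑methylene‑γ‑lactone (O–C6–C7–C11–C12; germacrane numbering, carbocycle C1–C10) is disconnected at C7–C11. The feature used is the C8 hydroxyl beside C7: C7 and C11 are both donor carbons, so C7 is reversed to an acceptor as a trans‑7,8‑epoxide. In one operation a phosphonoacetate carbanion (C11) tethered on O6 opens the epoxide at C7 with inversion, closing the lactone and releasing the C8 alcohol, and formaldehyde then installs C13 by Horner–Wadsworth–Emmons olefination. The precursor is an acyclic erythro epoxy alcohol phosphonoacetate made by Sharpless kinetic resolution; the ten‑membered ring is closed later by metathesis at C4=C5.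

Key step: step 4

Remark on the chemistry: atoms carry germacranolide numbers throughout (C13 exocyclic methylene, C14 the oxygenated carbon on C10, C15 the methyl on C4); compounds 1, 2, 5, 12 and 14 are taken as commercial.

Step 1
Reactants: 1 (E)-4,4-dimethoxybut-2-enal; 2 vinylmagnesium bromide
Product: 3 rac-(E)-6,6-dimethoxyhexa-1,4-dien-3-ol
Conditions: THF, −78 °C; then aq. NH4Cl
Reagents that add atoms: none
Why: 1,2-Grignard addition to the enal carbonyl should give the racemic bis-allylic alcohol (C6 carbinol with the C5 vinyl group and the E-C7=C8 alkene), the acetal masking C9.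

Step 2
Reactants: 3 rac-(E)-6,6-dimethoxyhexa-1,4-dien-3-ol
Product: 4 (1R)-1-[(2R,3S)-3-(dimethoxymethyl)oxiran-2-yl]prop-2-en-1-ol
Conditions: Ti(OiPr)4, D-(−)-diisopropyl tartrate, t-BuOOH (0.55 equiv), 4 Å molecular sieves, CH2Cl2, −20 °C
Reagents that add atoms: tert-butyl hydroperoxide, CC(C)(C)OO
Why: Sharpless asymmetric epoxidation run as a kinetic resolution: with the D-tartrate the (R)-alcohol is the fast enantiomer and its E-1,2-disubstituted alkene is epoxidized on the face that gives the erythro epoxy alcohol, which fixes C6, C7 and C8, while the (S)-alcohol can react only at its slower vinyl group and is separated.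

Step 3
Reactants: 4 (1R)-1-[(2R,3S)-3-(dimethoxymethyl)oxiran-2-yl]prop-2-en-1-ol; 5 2-(diethoxyphosphoryl)acetic acid
Product: 6 (1R)-1-[(2R,3S)-3-(dimethoxymethyl)oxiran-2-yl]prop-2-en-1-yl 2-(diethoxyphosphoryl)acetate
Conditions: DCC, DMAP (cat.), CH2Cl2, 0 °C to rt
Reagents that add atoms: none
Why: Steglich esterification acylates the secondary C6 hydroxyl under neutral conditions that leave the epoxide, the acetal and all three stereocenters untouched.

Step 4
Reactants: 6 (1R)-1-[(2R,3S)-3-(dimethoxymethyl)oxiran-2-yl]prop-2-en-1-yl 2-(diethoxyphosphoryl)acetate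
Product: 8 (4R,5R)-5-ethenyl-4-[(1S)-1-hydroxy-2,2-dimethoxyethyl]-3-methylideneoxolan-2-one, via phosphono lactone 7 (not isolated)
Conditions: KOtBu (1.05 equiv), THF, 0 °C to 40 °C; then (CH2O)n, 0 °C to rt
Reagents that add atoms: formaldehyde (from paraformaldehyde), C=O
Why: Proposed new method: KOtBu deprotonates the phosphonoacetate at C11 and the potassium carbanion opens the tethered trans-epoxide at C7 in an intramolecular SN2 alkylation that closes the γ-lactone (O–C6–C7–C11–C12) in the 5-exo-tet mode and frees the C8 alkoxide, which is quenched by proton transfer from the more acidic α-phosphono lactone 7; the resulting carbanion then undergoes Horner–Wadsworth–Emmons olefination with formaldehyde to install the C11=C13 methylene. The closest known reaction types are the telescoped intramolecular Michael addition/Horner–Wadsworth–Emmons olefination of phosphonoacetates of γ-hydroxy enones (same tether, same ring and same carbanion, with an enone in place of the epoxide), the epoxynitrile-type intramolecular alkylation of stabilized carbanions by epoxides, and the base-induced cyclization of 2,3-epoxy alcohol carbamates at the proximal epoxide carbon. C7 is the only stereocenter formed and is set by stereospecific inversion (backside attack anti to the C7–O bond), so the (6R)-carbinol and the trans-epoxide of the erythro epoxy alcohol should translate into the 4,5-trans lactone with C11 and the retained C8–OH in the required erythro relation. The step needs attack at C7 and not at C8 (6-endo) or through the enolate oxygen: the five-membered exo closure is geometrically preferred, C8 is deactivated towards substitution by the adjacent acetal carbon, and the phosphoryl group keeps the anion nucleophilic at carbon when the ester carbonyl is twisted out of conjugation in the ring-forming transition state. The main risk is the sluggishness of phosphonate carbanions towards epoxides, for which gentle warming or LiCl as additive is held in reserve.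

Step 5
Reactants: 8 (4R,5R)-5-ethenyl-4-[(1S)-1-hydroxy-2,2-dimethoxyethyl]-3-methylideneoxolan-2-one
Product: 11 (2S)-2-[(2R,3S)-2-ethenyl-4-methylidene-5-oxooxolan-3-yl]-2-(triethylsilyloxy)acetaldehyde, via silyl ether acetal 9 (not isolated), via collidinium salt 10 (not isolated)
Conditions: Et3SiOTf (3.5 equiv), 2,4,6-collidine (5 equiv), CH2Cl2, −40 °C to 0 °C; then H2O, rt
Reagents that add atoms: triethylsilyl trifluoromethanesulfonate, CC[Si](CC)(CC)OS(=O)(=O)C(F)(F)F; water, O
Why: The silyl triflate/hindered pyridine pair first silylates the C8 hydroxyl and then converts the dimethyl acetal by way of a collidinium salt into the aldehyde on addition of water, a mild chemoselective acetal cleavage that should leave the silyl ether, the methylene lactone and the α-stereocenter C8 untouched.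

Step 6
Reactants: 12 ethyl 4-methylpent-4-enoate
Product: 13 4-methylpent-4-enal
Conditions: i-Bu2AlH (1.05 equiv), CH2Cl2, −78 °C; then aq. potassium sodium tartrate
Reagents that add atoms: none
Why: Partial reduction of the ester at low temperature stops at the tetrahedral aluminium hemiacetal, which should release the aldehyde (C1–C4 with C15) on work-up.

Step 7
Reactants: 13 4-methylpent-4-enal; 14 (formylmethylene)triphenylphosphorane
Product: 15 (E)-6-methylhepta-2,6-dienal
Conditions: toluene, 80 °C
Reagents that add atoms: none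
Why: Wittig olefination with the stabilized formyl ylide should give the E-enal, adding C10 and C14.

Step 8
Reactants: 15 (E)-6-methylhepta-2,6-dienal
Product: 16 (Z)-2-iodo-6-methylhepta-2,6-dienal
Conditions: I2, K2CO3, DMAP (20 mol %), THF/H2O, rt
Reagents that add atoms: iodine, II
Why: Amine-catalysed α-iodination of the enal (conjugate addition of DMAP, iodination of the enolate, elimination) keeps the formyl group trans to the chain, so iodine ends up cis to C2, the geometry later needed for the Z-C1=C10 alkene.

Step 9
Reactants: 16 (Z)-2-iodo-6-methylhepta-2,6-dienal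
Product: 17 (Z)-2-iodo-6-methylhepta-2,6-dien-1-ol
Conditions: NaBH4, CeCl3·7H2O, MeOH, 0 °C
Reagents that add atoms: none
Why: Luche reduction should deliver hydride 1,2 to the enal and leave the alkenyl iodide and its geometry intact.

Step 10
Reactants: 17 (Z)-2-iodo-6-methylhepta-2,6-dien-1-ol
Product: 18 (Z)-2-iodo-6-methylhepta-2,6-dien-1-yl 3-methylbutanoate
Conditions: 3-methylbutanoyl chloride, pyridine, DMAP (cat.), CH2Cl2, 0 °C
Reagents that add atoms: 3-methylbutanoyl chloride, CC(C)CC(Cl)=O
Why: Acylation of the primary allylic alcohol installs the C14 isovalerate of the target before fragment union.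

Step 11
Reactants: 11 (2S)-2-[(2R,3S)-2-ethenyl-4-methylidene-5-oxooxolan-3-yl]-2-(triethylsilyloxy)acetaldehyde; 18 (Z)-2-iodo-6-methylhepta-2,6-dien-1-yl 3-methylbutanoate
Product: 19 (4S,5R)-5-ethenyl-4-[(1S,2R,3Z)-2-hydroxy-7-methyl-3-{[(3-methylbutanoyl)oxy]methyl}-1-(triethylsilyloxy)octa-3,7-dien-1-yl]-3-methylideneoxolan-2-one
Conditions: CrCl2 (6 equiv), NiCl2 (2 mol %), DMSO, rt
Reagents that add atoms: none
Why: Nozaki–Hiyama–Kishi coupling: the alkenyl iodide is activated by nickel and passed to trivalent chromium with retention of geometry, and the alkenylchromium should add only to the aldehyde (lactone and esters untouched) anti to the α-silyloxy group (Felkin–Anh polar model), setting C9 as R, erythro to C8.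

Step 12
Reactants: 19 (9R)-allylic alcohol from step 11
Product: 20 (4S,5R)-4-[(1S,2R,3Z)-2-acetoxy-7-methyl-3-{[(3-methylbutanoyl)oxy]methyl}-1-(triethylsilyloxy)octa-3,7-dien-1-yl]-5-ethenyl-3-methylideneoxolan-2-one
Conditions: Ac2O, Et3N, DMAP (cat.), CH2Cl2, 0 °C
Reagents that add atoms: acetic anhydride, CC(=O)OC(C)=O
Why: DMAP-catalysed acetylation of the only free hydroxyl places the C9 acetate while O8 stays silylated, so the two secondary oxygens remain differentiated.

Step 13
Reactants: 20 seco-diene acetate from step 12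
Product: 21 (6R,7S,8S,9R)-9-acetoxy-14-(3-methylbutanoyloxy)-8-(triethylsilyloxy)germacra-1(10)Z,4Z,11(13)-trien-12,6-olide
Conditions: second-generation Grubbs catalyst RuCl2(=CHPh)(PCy3)(H2IMes) (15 mol %), toluene (1 mM), 80 °C
Reagents that add atoms: none
Why: Ring-closing metathesis between the C5 vinyl group and the 1,1-disubstituted C4 alkene releases ethylene and should close the ten-membered carbocycle with C4=C5 in the Z geometry favoured by the (Z,Z)-cyclodeca-1,5-diene ring, the hindered C1=C10 alkene and the electron-poor methylene lactone being expected to stay out of the catalytic cycle.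

Step 14
Reactants: 21 macrocyclic triethylsilyl ether from step 13
Product: 22 (6R,7R,8S,9R)-9-acetoxy-8-hydroxy-14-(3-methylbutanoyloxy)germacra-1(10)Z,4Z,11(13)-trien-12,6-olide (CNP0603244.1)
Conditions: HF·pyridine, THF/pyridine, 0 °C
Reagents that add atoms: none
Why: Cleavage of the triethylsilyl ether with buffered HF, without generating an alkoxide at O8, should free the C8 hydroxyl without 1,2-migration of the neighbouring acetate and give the target.

Compound list
1 | (E)-4,4-dimethoxybut-2-enal | COC(OC)/C=C/C=O | starting material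
2 | vinylmagnesium bromide | C=C[Mg]Br | starting material
3 | rac-(E)-6,6-dimethoxyhexa-1,4-dien-3-ol | C=CC(O)/C=C/C(OC)OC | intermediate
4 | (1R)-1-[(2R,3S)-3-(dimethoxymethyl)oxiran-2-yl]prop-2-en-1-ol (erythro, trans-epoxide) | C=C[C@@H](O)[C@H]1O[C@@H]1C(OC)OC | intermediate
5 | 2-(diethoxyphosphoryl)acetic acid | CCOP(=O)(CC(=O)O)OCC | starting material
6 | (1R)-1-[(2R,3S)-3-(dimethoxymethyl)oxiran-2-yl]prop-2-en-1-yl 2-(diethoxyphosphoryl)acetate | C=C[C@@H](OC(=O)CP(=O)(OCC)OCC)[C@H]1O[C@@H]1C(OC)OC | intermediate
7 | diethyl [(4R,5R)-5-ethenyl-4-[(1S)-1-hydroxy-2,2-dimethoxyethyl]-2-oxooxolan-3-yl]phosphonate (both C11 epimers, present as potassium salt) | CCOP(=O)(OCC)C1C(=O)O[C@H](C=C)[C@H]1[C@H](O)C(OC)OC | intermediate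
8 | (4R,5R)-5-ethenyl-4-[(1S)-1-hydroxy-2,2-dimethoxyethyl]-3-methylideneoxolan-2-one | C=C1C(=O)O[C@H](C=C)[C@H]1[C@H](O)C(OC)OC | intermediate
9 | (4S,5R)-4-[(1S)-2,2-dimethoxy-1-(triethylsilyloxy)ethyl]-5-ethenyl-3-methylideneoxolan-2-one | C=C1C(=O)O[C@H](C=C)[C@H]1[C@H](O[Si](CC)(CC)CC)C(OC)OC | intermediate
10 | 1-{(2S)-2-[(2R,3S)-2-ethenyl-4-methylidene-5-oxooxolan-3-yl]-1-methoxy-2-(triethylsilyloxy)ethyl}-2,4,6-trimethylpyridinium triflate (both C9 epimers) | C=C1C(=O)O[C@H](C=C)[C@H]1[C@H](O[Si](CC)(CC)CC)C(OC)[n+]1c(C)cc(C)cc1C.[O-]S(=O)(=O)C(F)(F)F | intermediate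
11 | (2S)-2-[(2R,3S)-2-ethenyl-4-methylidene-5-oxooxolan-3-yl]-2-(triethylsilyloxy)acetaldehyde | C=C1C(=O)O[C@H](C=C)[C@H]1[C@H](O[Si](CC)(CC)CC)C=O | intermediate
12 | ethyl 4-methylpent-4-enoate | CCOC(=O)CCC(C)=C | starting material
13 | 4-methylpent-4-enal | O=CCCC(C)=C | intermediate
14 | (formylmethylene)triphenylphosphorane | O=CC=P(c1ccccc1)(c1ccccc1)c1ccccc1 | starting material
15 | (E)-6-methylhepta-2,6-dienal | O=C/C=C/CCC(C)=C | intermediate
16 | (Z)-2-iodo-6-methylhepta-2,6-dienal | O=C/C(I)=C/CCC(C)=C | intermediate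
17 | (Z)-2-iodo-6-methylhepta-2,6-dien-1-ol | OC/C(I)=C/CCC(C)=C | intermediate
18 | (Z)-2-iodo-6-methylhepta-2,6-dien-1-yl 3-methylbutanoate | CC(C)CC(=O)OC/C(I)=C/CCC(C)=C | intermediate
19 | (4S,5R)-5-ethenyl-4-[(1S,2R,3Z)-2-hydroxy-7-methyl-3-{[(3-methylbutanoyl)oxy]methyl}-1-(triethylsilyloxy)octa-3,7-dien-1-yl]-3-methylideneoxolan-2-one | C=C1C(=O)O[C@H](C=C)[C@H]1[C@H](O[Si](CC)(CC)CC)[C@H](O)/C(COC(=O)CC(C)C)=C\CCC(C)=C | intermediate
20 | (4S,5R)-4-[(1S,2R,3Z)-2-acetoxy-7-methyl-3-{[(3-methylbutanoyl)oxy]methyl}-1-(triethylsilyloxy)octa-3,7-dien-1-yl]-5-ethenyl-3-methylideneoxolan-2-one | C=C1C(=O)O[C@H](C=C)[C@H]1[C@H](O[Si](CC)(CC)CC)[C@H](OC(C)=O)/C(COC(=O)CC(C)C)=C\CCC(C)=C | intermediate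
21 | (6R,7S,8S,9R)-9-acetoxy-14-(3-methylbutanoyloxy)-8-(triethylsilyloxy)germacra-1(10)Z,4Z,11(13)-trien-12,6-olide | C=C1C(=O)O[C@@H]2/C=C(/C)CC/C=C(/COC(=O)CC(C)C)[C@@H](OC(C)=O)[C@@H](O[Si](CC)(CC)CC)[C@@H]12 | intermediate
22 | (6R,7R,8S,9R)-9-acetoxy-8-hydroxy-14-(3-methylbutanoyloxy)germacra-1(10)Z,4Z,11(13)-trien-12,6-olide (CNP0603244.1) | C=C1C(=O)O[C@@H]2/C=C(/C)CC/C=C(/COC(=O)CC(C)C)[C@@H](OC(C)=O)[C@@H](O)[C@@H]12 | target

Total step count: 14. Longest linear sequence: 9 steps (steps 1–5 and 11–14, or equally steps 6–10 and 11–14).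

Steps most likely to fail

1. Step 4 (Proposed new method). The phosphonate carbanion may be too sluggish to open the epoxide, or may react through the distal carbon or the enolate oxygen, so that warming leads to decomposition instead of lactone closure. The fallback uses known radical chemistry, sets out from epoxy alcohol 4 and comes back at silyl ether acetal 9. O-Propargylation of 4 (NaH, propargyl bromide, Bu4NI, THF, 0 °C) should give the propargyl ether of 4, F1. Cp2TiCl (trivalent titanium, from Cp2TiCl2 and Zn dust, THF, rt, slow addition) opens the epoxide homolytically; the C7 radical closes 5-exo-dig onto the alkyne, still forming C7–C11 in the ring closure, and after reduction of the vinyl radical gives the 3-methylideneoxolane alcohol (1S)-1-[(2R,3R)-2-ethenyl-4-methylideneoxolan-3-yl]-2,2-dimethoxyethan-1-ol, F2. The C8–O bond is untouched and C7 is set trans to the C6 vinyl group in the ring closure; only the C7 radical can cyclize, so material opened the other way is removed as acyclic by-product. Silylation (Et3SiCl, imidazole, DMF) gives the triethylsilyl ether of F2, F3. Allylic oxidation of the ring CH2 next to oxygen (CrO3·3,5-dimethylpyrazole, CH2Cl2, −20 °C) gives lactone 9, which is taken to aldehyde 11 with Et3SiOTf/2,4,6-collidine and water as in step 5.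

2. Step 13. The ruthenium alkylidene formed at C5 may close onto the trisubstituted C1=C10 alkene (six-membered ring, loss of the C1–C4 chain) or oligomerize instead of closing the ten-membered ring. The fallback masks the competing alkene as a temporary epoxide, sets out from allylic alcohol 19 and comes back at macrocycle 21. Hydroxyl-directed epoxidation (VO(acac)2 cat., t-BuOOH, CH2Cl2, 0 °C) touches only the C1=C10 alkene and should give the 1,10-epoxy alcohol of 19, F4. One diastereomer is drawn; either serves, because both epoxide carbons return to sp2. Acetylation (Ac2O, Et3N, DMAP) gives the epoxy acetate F5. Ring-closing metathesis under the conditions of step 13, now with only the two intended alkenes available, gives the macrocyclic 1,10-epoxide F6. Stereospecific deoxygenation with retention (CH3ReO3 cat., PPh3, benzene, rt) restores the Z-C1=C10 alkene and gives 21.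

3. Step 11. Facial selectivity at C9 may be poor if a chelated transition state competes with the Felkin–Anh mode. The fallback sets C9 by ketone reduction instead of by addition, sets out from 19 obtained as a C9 epimer mixture and comes back at 19. Oxidation (Dess–Martin periodinane, NaHCO3, CH2Cl2, 0 °C) gives the α′-silyloxy enone F7. Reagent-controlled 1,2-reduction (oxazaborolidine-catalysed catecholborane reduction, catalyst enantiomer chosen for the 9R alcohol, toluene, −78 °C) should return 19 as the single 9R epimer.

Further compounds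
F1 | step 4 | (2S,3R)-2-(dimethoxymethyl)-3-[(1R)-1-(prop-2-yn-1-yloxy)prop-2-en-1-yl]oxirane (propargyl ether of 4) | C=C[C@@H](OCC#C)[C@H]1O[C@@H]1C(OC)OC
F2 | step 4 | (1S)-1-[(2R,3R)-2-ethenyl-4-methylideneoxolan-3-yl]-2,2-dimethoxyethan-1-ol | C=C1CO[C@H](C=C)[C@H]1[C@H](O)C(OC)OC
F3 | step 4 | triethylsilyl ether of F2 | C=C1CO[C@H](C=C)[C@H]1[C@H](O[Si](CC)(CC)CC)C(OC)OC
F4 | step 13 | 1,10-epoxy alcohol of 19 | C=C1C(=O)O[C@H](C=C)[C@H]1[C@H](O[Si](CC)(CC)CC)[C@H](O)[C@@]1(COC(=O)CC(C)C)O[C@H]1CCC(C)=C
F5 | step 13 | C9 acetate of F4 | C=C1C(=O)O[C@H](C=C)[C@H]1[C@H](O[Si](CC)(CC)CC)[C@H](OC(C)=O)[C@@]1(COC(=O)CC(C)C)O[C@H]1CCC(C)=C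
F6 | step 13 | macrocyclic 1,10-epoxide (1,10-epoxide of 21) | C=C1C(=O)O[C@@H]2/C=C(/C)CC[C@@H]3O[C@]3(COC(=O)CC(C)C)[C@@H](OC(C)=O)[C@@H](O[Si](CC)(CC)CC)[C@@H]12
F7 | step 11 | C9 ketone (enone) of 19 | C=C1C(=O)O[C@H](C=C)[C@H]1[C@H](O[Si](CC)(CC)CC)C(=O)/C(COC(=O)CC(C)C)=C\CCC(C)=C
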